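The route rests on cutting the C3–C4 bond of the glutarate chain (C1 = sinapyl ester carbonyl, C5 = free acid). The feature exploited is the tertiary carbinol C3, flanked by CH3 and two CH2C(=O) arms. Without C4–C5 it is a methyl ketone lying 1,3 to the C1 ester carbonyl, a pair of oxygens that can clamp a chiral copper centre. In one operation a malonic half thioester adds to C3 and sheds CO2. This makes the bond, the sole stereocentre and a C5 thioester that keeps the two arms chemically distinct. The precursor is (Z)-sinapyl acetoacetate with the phenol on the benzene ring, the only ring and a spectator, masked as a silyl ether.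

Key step: step 6

Remark on descriptors: C3 keeps one spatial arrangement from step 6 to the end. It reads (S) while C5 is a thioester, because the sulfur-bearing arm outranks the ester arm. It reads (R) once C5 is a carboxylic acid, because the ester arm then outranks the acid arm. No inversion is implied.

Assumption: the route is written for the ligand enantiomer that gives (3S)-13. The two are equally available, and experiment shows which is needed.

Ligand: t-Bu-box = 2,2'-(propane-2,2-diyl)bis(4-tert-butyl-4,5-dihydro-1,3-oxazole).

Handling: all Z-alkenes are kept out of light.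

Step 1
Reactants: 1 syringaldehyde (4-hydroxy-3,5-dimethoxybenzaldehyde)
Product: 2 4-[(tert-butyldimethylsilyl)oxy]-3,5-dimethoxybenzaldehyde
Conditions: TBSCl (1.2 equiv), imidazole (2.5 equiv), DMF, rt
Reagents that add atoms: tert-butyldimethylsilyl chloride (TBSCl), CC(C)(C)[Si](C)(C)Cl
Why: Imidazole-promoted O-silylation of an acidic phenol is routine even between two methoxy groups, and it masks a phenol that would otherwise quench the olefination base, bind copper and be oxidised by silver later.

Step 2
Reactants: 2 4-[(tert-butyldimethylsilyl)oxy]-3,5-dimethoxybenzaldehyde; 3 methyl bis(2,2,2-trifluoroethyl)phosphonoacetate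
Product: 4 methyl (2Z)-3-{4-[(tert-butyldimethylsilyl)oxy]-3,5-dimethoxyphenyl}prop-2-enoate
Conditions: 3 (1.1 equiv), KN(SiMe3)2 (1.1 equiv), 18-crown-6 (3 equiv), THF, −78 °C
Reagents that add atoms: none
Why: In the Still–Gennari olefination the electron-poor phosphonate and the dissociated potassium counter-ion make elimination from the kinetic adduct faster than its equilibration, which should set the Z geometry with an aromatic aldehyde.

Step 3
Reactants: 4 methyl (2Z)-3-{4-[(tert-butyldimethylsilyl)oxy]-3,5-dimethoxyphenyl}prop-2-enoate
Product: 5 (2Z)-3-{4-[(tert-butyldimethylsilyl)oxy]-3,5-dimethoxyphenyl}prop-2-en-1-ol ((Z)-sinapyl alcohol silyl ether)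
Conditions: i-Bu2AlH (2.5 equiv), CH2Cl2, −78 °C; aqueous Rochelle salt
Reagents that add atoms: none
Why: 1,2-Reduction of an enoate with i-Bu2AlH delivers hydride to the carbonyl carbon only, so the Z-alkene is untouched and the aryl silyl ether is inert.

Step 4
Reactants: 5 (Z)-sinapyl alcohol silyl ether; 6 2,2,6-trimethyl-4H-1,3-dioxin-4-one
Product: 8 (2Z)-3-{4-[(tert-butyldimethylsilyl)oxy]-3,5-dimethoxyphenyl}prop-2-en-1-yl 3-oxobutanoate ((Z)-sinapyl acetoacetate silyl ether), via acetylketene 7 (not isolated)
Conditions: 6 (1.3 equiv), toluene, 110 °C, acetone distilled off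
Reagents that add atoms: none
Why: Thermal retro-hetero-Diels–Alder cleavage of 6 releases acetylketene 7, which the primary allylic alcohol traps under neutral conditions (acylketene acetoacetylation) well below the temperature of a Carroll rearrangement, so alkene geometry and silyl ether survive.

Step 5
Reactants: 9 2,2-dimethyl-1,3-dioxane-4,6-dione (Meldrum's acid); 10 thiophenol
Product: 11 3-oxo-3-(phenylsulfanyl)propanoic acid (malonic acid half thioester)
Conditions: PhSH (1.0 equiv), toluene, 90 °C; NaHCO3 extraction, then acidification
Reagents that add atoms: none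
Why: Nucleophilic ring opening of Meldrum's acid by a thiol with loss of acetone is the standard one-step entry to malonic half thioesters, the temperature stays below that of product decarboxylation, and acid–base extraction purifies the acid.

Step 6
Reactants: 8 (Z)-sinapyl acetoacetate silyl ether; 11 3-oxo-3-(phenylsulfanyl)propanoic acid
Product: 13 (2Z)-3-{4-[(tert-butyldimethylsilyl)oxy]-3,5-dimethoxyphenyl}prop-2-en-1-yl (3S)-3-hydroxy-3-methyl-5-oxo-5-(phenylsulfanyl)pentanoate, via C4-carboxy aldol adduct 12 (not isolated)
Conditions: Cu(OTf)2 (20 mol %), t-Bu-box (22 mol %, enantiomer that gives (3S)-13), 2,6-lutidine (20 mol %), 11 (2 equiv, in portions), THF, 0 °C to rt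
Reagents that add atoms: none
Why: Proposed new method: divalent copper held by the C2-symmetric bisoxazoline should bind 8 through the C3 ketone oxygen and the C1 ester carbonyl oxygen as a flat six-membered chelate, the carboxylate of 11 enolises and attacks the activated C3 to give adduct 12, and irreversible loss of CO2 from 12 pulls the otherwise reversible ketone aldol forward to thioester 13. The closest known reaction type is the decarboxylative aldol addition of malonic half thioesters to aldehydes and to activated ketones (isatins, α-keto esters, trifluoromethyl ketones) under Cu(OTf)2–bisoxazoline or cinchona catalysis, together with copper–bisoxazoline Mukaiyama aldol additions to chelating pyruvates; an enolisable β-keto ester has not been shown as the acceptor. No ring is closed, and one C–C bond (C3–C4) is formed. C3 is controlled by the ligand alone, since CH3 and CH2CO2R are too alike for substrate bias: in the square-planar chelate of the required enantiomer the tert-butyl group beside the ketone covers the si face (O > CH2CO2R > CH3), so attack on the re face should give (3S)-13, and the C2 axis makes both chelate orientations equivalent. The step needs addition to win over enolisation of 8 and the ketone to win over the ester carbonyls, which is secured by two-point binding that activates only C3, by the absence of any base stronger than the carboxylate of 11 (the excess acid keeps lutidine protonated and the copper enolate of 8 a reversible resting state) and by the silyl ether, which keeps the phenol from binding to or being oxidised by copper. Because C4–C5 arrives as a thioester, C5 stays distinguishable from the C1 oxygen ester for the next step.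

Step 7
Reactants: 13 S-phenyl thioester (3S)
Product: 14 (3R)-5-{[(2Z)-3-{4-[(tert-butyldimethylsilyl)oxy]-3,5-dimethoxyphenyl}prop-2-en-1-yl]oxy}-3-hydroxy-3-methyl-5-oxopentanoic acid
Conditions: AgOCOCF3 (2 equiv), 2,6-lutidine (2.5 equiv), THF/H2O 4:1, 0 °C to rt, dark; filtration, pH 3 work-up
Reagents that add atoms: water, O
Why: In this thiophilic silver-assisted thioester hydrolysis the soft silver cation binds sulfur and removes it as insoluble AgSPh, so water attacks only C5 while the C1 oxygen ester, silyl ether and Z-alkene are left alone, lutidine takes up the liberated CF3CO2H, and C3 is not touched (only its descriptor changes to R).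

Step 8
Reactants: 14 silyl-protected acid (3R)
Product: 15 (3R)-3-hydroxy-5-{[(2Z)-3-(4-hydroxy-3,5-dimethoxyphenyl)prop-2-en-1-yl]oxy}-3-methyl-5-oxopentanoic acid (target)
Conditions: Bu4NF (2 equiv), AcOH (3 equiv), THF, 0 °C; pH 3 work-up
Reagents that add atoms: none
Why: Fluoride-induced cleavage of an aryl silyl ether is fast at 0 °C, and the acetic acid buffer protonates the phenoxide as it forms, which should prevent vinylogous expulsion of the carboxylate (quinone methide formation), ester cleavage and retro-aldol.

Compound list
1 | syringaldehyde | COc1cc(C=O)cc(OC)c1O | starting material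
2 | 4-[(tert-butyldimethylsilyl)oxy]-3,5-dimethoxybenzaldehyde | COc1cc(C=O)cc(OC)c1O[Si](C)(C)C(C)(C)C | intermediate
3 | methyl bis(2,2,2-trifluoroethyl)phosphonoacetate | COC(=O)CP(=O)(OCC(F)(F)F)OCC(F)(F)F | starting material
4 | methyl (2Z)-3-{4-[(tert-butyldimethylsilyl)oxy]-3,5-dimethoxyphenyl}prop-2-enoate | COc1cc(/C=C\C(=O)OC)cc(OC)c1O[Si](C)(C)C(C)(C)C | intermediate
5 | (Z)-sinapyl alcohol tert-butyldimethylsilyl ether | COc1cc(/C=C\CO)cc(OC)c1O[Si](C)(C)C(C)(C)C | intermediate
6 | 2,2,6-trimethyl-4H-1,3-dioxin-4-one | CC1=CC(=O)OC(C)(C)O1 | starting material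
7 | acetylketene (but-1-ene-1,3-dione; transient) | CC(=O)C=C=O | intermediate
8 | (Z)-sinapyl acetoacetate tert-butyldimethylsilyl ether | COc1cc(/C=C\COC(=O)CC(C)=O)cc(OC)c1O[Si](C)(C)C(C)(C)C | intermediate
9 | 2,2-dimethyl-1,3-dioxane-4,6-dione | CC1(C)OC(=O)CC(=O)O1 | starting material
10 | thiophenol | Sc1ccccc1 | starting material
11 | 3-oxo-3-(phenylsulfanyl)propanoic acid | OC(=O)CC(=O)Sc1ccccc1 | intermediate
12 | C4-carboxy aldol adduct (as 13 with CO2H on C4; C3 S, C4 either configuration; transient) | COc1cc(/C=C\COC(=O)C[C@](C)(O)C(C(=O)O)C(=O)Sc2ccccc2)cc(OC)c1O[Si](C)(C)C(C)(C)C | intermediate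
13 | (3S)-S-phenyl thioester of the phenol-silylated target | COc1cc(/C=C\COC(=O)C[C@](C)(O)CC(=O)Sc2ccccc2)cc(OC)c1O[Si](C)(C)C(C)(C)C | intermediate
14 | (3R)-phenol-silylated target acid | COc1cc(/C=C\COC(=O)C[C@](C)(O)CC(=O)O)cc(OC)c1O[Si](C)(C)C(C)(C)C | intermediate
15 | (Z)-sinapyl hydrogen (3R)-3-hydroxy-3-methylglutarate (CNP0150281.1) | COc1cc(/C=C\COC(=O)C[C@](C)(O)CC(=O)O)cc(OC)c1O | target

Total step count: 8. Longest linear sequence: 7 (steps 1–4, then 6–8). Step 5 is a one-step side branch.

Steps most likely to fail

1. Step 6.
- What may go wrong: the acceptor may be drained into its copper enolate, so that the half thioester merely decarboxylates. Facial discrimination at the chelate may also be poor.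
- Fallback: known chemistry with no C–C bond formation. It sets out from 5, rejoins the route at 14 and leaves out steps 4–7.
- The whole C1–C5 unit is taken as the prochiral, commercially available 3-hydroxy-3-methylglutaric anhydride F1 (1.5 equiv). It is opened by alcohol 5 in a cinchona-alkaloid-catalysed desymmetrising alcoholysis.
- The catalyst is hydroquinidine anthraquinone-1,4-diyl diether, (DHQD)2AQN, or its hydroquinine pseudoenantiomer, whichever favours the (R)-acid, in Et2O/toluene at −20 °C. This reaction type is established for 3-substituted glutaric anhydrides.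
- Enantiomeric purity is then raised by crystallising the 1-phenylethylammonium salt F2 (amine enantiomer as required to deposit the (R)-acid). Cold aqueous KHSO4 releases 14.

2. Step 7.
- What may go wrong: the neighbouring tertiary hydroxyl may capture the silver-activated acyl group. This would close a β-lactone that then fragments or reopens without stereocontrol. Acid-induced ionisation of the electron-rich allylic ester is a second risk.
- Fallback: it sets out from 13 and rejoins at 15. The internal nucleophile is masked first.
- Et3SiOTf and 2,6-lutidine in CH2Cl2 at −78 °C convert 13 into the tertiary triethylsilyl ether thioester F3.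
- Thiophilic hydrolysis (AgOCOCF3, 2,6-lutidine, THF/H2O) then gives the doubly silylated acid F4.
- Excess buffered Bu4NF/AcOH removes both silyl groups in one operation to give 15, so only one step is added.

3. Step 2.
- What may go wrong: Z selectivity may erode in the olefination, or the electron-rich cinnamate may drift from Z to E.
- Fallback: it sets out from 2 and rejoins at 5. The geometry is set by syn hydrogenation instead of olefination.
- Corey–Fuchs reaction of 2 (CBr4, PPh3, CH2Cl2, 0 °C) gives the 1,1-dibromoalkene F5.
- n-BuLi (2.2 equiv, THF, −78 °C) followed by paraformaldehyde gives the propargylic alcohol F6.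
- Semi-hydrogenation (H2, Pd/CaCO3 poisoned with Pb(OAc)2, quinoline, EtOAc; Lindlar reduction) delivers 5.

Further compounds
F1 | step 6 | 3-hydroxy-3-methylglutaric anhydride (4-hydroxy-4-methyloxane-2,6-dione) | CC1(O)CC(=O)OC(=O)C1
F2 | step 6 | 1-phenylethylammonium salt of 14 (one amine enantiomer, its stereocentre left unspecified in the SMILES) | COc1cc(/C=C\COC(=O)C[C@](C)(O)CC(=O)[O-])cc(OC)c1O[Si](C)(C)C(C)(C)C.CC([NH3+])c1ccccc1
F3 | step 7 | (3S)-3-O-triethylsilyl ether of thioester 13 | COc1cc(/C=C\COC(=O)C[C@](C)(O[Si](CC)(CC)CC)CC(=O)Sc2ccccc2)cc(OC)c1O[Si](C)(C)C(C)(C)C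
F4 | step 7 | (3R)-3-O-triethylsilyl ether of acid 14 | COc1cc(/C=C\COC(=O)C[C@](C)(O[Si](CC)(CC)CC)CC(=O)O)cc(OC)c1O[Si](C)(C)C(C)(C)C
F5 | step 2 | tert-butyl[4-(2,2-dibromoethenyl)-2,6-dimethoxyphenoxy]dimethylsilane | COc1cc(C=C(Br)Br)cc(OC)c1O[Si](C)(C)C(C)(C)C
F6 | step 2 | 3-{4-[(tert-butyldimethylsilyl)oxy]-3,5-dimethoxyphenyl}prop-2-yn-1-ol | COc1cc(C#CCO)cc(OC)c1O[Si](C)(C)C(C)(C)C
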